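The route rests on disconnecting each 2,3-diaryl-2,3-dihydrobenzofuran across O1–C2 and C3a–C3 into an o-quinone diazide and an (E)-stilbene. It exploits that in the dihydrobenzofuran carrying the 2,4-dihydroxyphenyl group the benzo carbon C3a lies between the oxygen-bearing carbons C4 and C7a: C3a–C7a–O1 is the carbene carbon, carbonyl carbon and oxygen of a masked 2-diazo-1,3-dione. In one operation a chiral dirhodium carbene from a 6-bromo-2-diazo-3-silyloxycyclohexadienone adds across silylated oxyresveratrol with loss of N2, setting both stereocentres trans. The same annulation, after a Heck reaction, builds the second ring; a final Heck reaction and desilylation finish.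

Key step: step 6

Remarks: TBS = tert-butyldimethylsilyl, TIPS = triisopropylsilyl, TBSO/TIPSO = the silyloxy groups. Each 2,3-dihydrobenzofuran is numbered O1, C2, C3, C3a, C4–C7, C7a.
In each of steps 6 and 14, Rh2(PTTL)4 is used as the enantiomer that leads to the (2S,3S) ring.

Step 1
Reactants: 1 oxyresveratrol, (E)-4-[2-(3,5-dihydroxyphenyl)ethenyl]benzene-1,3-diol
Product: 2 (E)-2,4,3′,5′-tetrakis(TBSO)stilbene
Conditions: TBSCl (5 equiv), imidazole, DMF, rt
Reagents that add atoms: tert-butyldimethylsilyl chloride, CC(C)(C)[Si](C)(C)Cl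
Why: Imidazole-promoted O-silylation of the four phenols (silyl ether formation), which keeps the 2,4-dioxygenated ring a strong donor for step 6.

Step 2
Reactants: 3 2-nitroresorcinol (2-nitrobenzene-1,3-diol)
Product: 4 4-bromo-2-nitrobenzene-1,3-diol
Conditions: Br2 (1.0 equiv), AcOH, 0 °C to rt
Reagents that add atoms: bromine, BrBr
Why: Electrophilic aromatic bromination, in which only the two equivalent positions ortho/para to the hydroxyls are activated and the nitro group should slow a second bromination.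

Step 3
Reactants: 4 4-bromo-2-nitrobenzene-1,3-diol
Product: 5 6-bromo-2-nitro-3-(TIPSO)phenol
Conditions: TIPSCl (1.05 equiv), imidazole, CH2Cl2, 0 °C
Reagents that add atoms: triisopropylsilyl chloride, CC(C)[Si](Cl)(C(C)C)C(C)C
Why: Site-selective O-silylation, since the hydroxyl flanked by Br and NO2 is shielded and the bulky silyl chloride should take the hydroxyl para to bromine.

Step 4
Reactants: 5 6-bromo-2-nitro-3-(TIPSO)phenol
Product: 6 2-amino-6-bromo-3-(TIPSO)phenol
Conditions: H2 (1 atm), 5% Pt/C (sulfided), EtOAc, rt; used at once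
Reagents that add atoms: none
Why: Chemoselective catalytic hydrogenation of the nitro group over sulfided platinum, which should leave the C–Br bond and the silyl ether intact.

Step 5
Reactants: 6 2-amino-6-bromo-3-(TIPSO)phenol
Product: 7 6-bromo-2-diazo-3-(TIPSO)cyclohexa-3,5-dien-1-one (o-quinone diazide)
Conditions: t-BuONO (1.2 equiv), CH2Cl2/MeCN, 0 °C, dark
Reagents that add atoms: tert-butyl nitrite, CC(C)(C)ON=O
Why: Diazotisation of the o-aminophenol with an alkyl nitrite, after which the diazonium ion loses the phenolic proton and is isolated as the neutral o-quinone diazide.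

Step 6
Reactants: 7 6-bromo-2-diazo-3-(TIPSO)cyclohexa-3,5-dien-1-one; 2 (E)-2,4,3′,5′-tetrakis(TBSO)stilbene
Product: 9 (2S,3S)-7-bromo-2-[2,4-bis(TBSO)phenyl]-3-[3,5-bis(TBSO)phenyl]-4-(TIPSO)-2,3-dihydrobenzofuran (2,3-trans), via aryloxide/benzylic-cation zwitterion 8 (not isolated)
Conditions: Rh2(PTTL)4 [dirhodium tetrakis(N-phthaloyl-tert-leucinate)] (1 mol %; whichever enantiomer leads to (2S,3S)-9), 2 (2 equiv), PhCF3, 40 °C, slow addition of 7, dark
Reagents that add atoms: none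
Why: Proposed new method: Rh2(PTTL)4 extrudes N2 from 7 to give an electrophilic 2-oxidoaryl (α-oxo) rhodium carbene; the alkene carbon of 2 that carries the 3,5-bis(silyloxy)phenyl group attacks the carbene carbon (future C3a), because only this regiochemistry puts the positive charge on the benzylic carbon next to the 2,4-bis(silyloxy)phenyl group (zwitterion 8), and the re-aromatised aryloxide then captures this cation. The closest known reaction type is the formal (3+2) cycloaddition of o-quinone diazides and cyclic 2-diazo-1,3-diones (ketocarbene 1,3-dipoles) with enol ethers and styrenes to 2,3-dihydrofurans under Rh2(OAc)4 or heat; new here are the 1,2-diarylethene partner and enantiocontrol by a tert-leucinate-derived dirhodium carboxylate, known so far for cyclopropanation of styrenes with cyclic diacceptor carbenes. The dihydrofuran ring closes by O1–C2 bond formation, a 5-exo-trig attack of the aryloxide on the exocyclic quinone-methide-type C=C of the cation (cation collapse), after the intermolecular C3a–C3 bond. C3 is set in the C–C bond-forming step by the chiral ligand sphere of the catalyst, which selects the enantioface of the E-alkene, and C2 is set relative to C3 in the ring closure, which places the two aryl groups trans (less hindered rotamer of 8 and also the thermodynamic isomer, since the benzylic C2–O bond can reopen to the same cation). The step needs site selectivity on the diazide, regioselectivity on the alkene and chemoselectivity for the alkene over the electron-rich arenes: the silylated oxygen at C4 leaves only the C7a oxygen for ring closure, the donor pattern of the two aryl groups polarises the alkene, and the bulky silyl ethers shield the open ring positions of 2.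

Step 7
Reactants: 10 3,5-dihydroxybenzaldehyde
Product: 11 3,5-bis(TBSO)benzaldehyde
Conditions: TBSCl (2.4 equiv), imidazole, DMF, rt
Reagents that add atoms: tert-butyldimethylsilyl chloride, CC(C)(C)[Si](C)(C)Cl
Why: Imidazole-promoted O-silylation of both phenols (silyl ether formation).

Step 8
Reactants: 11 3,5-bis(TBSO)benzaldehyde
Product: 12 3,5-bis(TBSO)styrene
Conditions: Ph3PCH3Br, NaN(SiMe3)2, THF, 0 °C to rt
Reagents that add atoms: methyltriphenylphosphonium bromide, C[P+](c1ccccc1)(c1ccccc1)c1ccccc1.[Br-]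
Why: Wittig methylenation of the aldehyde with the non-stabilised ylide, under an amide base that should spare the aryl silyl ethers.

Step 9
Reactants: 9 (2S,3S)-7-bromo-2-[2,4-bis(TBSO)phenyl]-3-[3,5-bis(TBSO)phenyl]-4-(TIPSO)-2,3-dihydrobenzofuran; 12 3,5-bis(TBSO)styrene
Product: 13 (2S,3S)-7-[(E)-2-[3,5-bis(TBSO)phenyl]ethenyl]-2-[2,4-bis(TBSO)phenyl]-3-[3,5-bis(TBSO)phenyl]-4-(TIPSO)-2,3-dihydrobenzofuran
Conditions: Pd2(dba)3 (2.5 mol %), P(t-Bu)3·HBF4 (10 mol %), Cy2NMe, 1,4-dioxane, 80 °C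
Reagents that add atoms: none
Why: Mizoroki–Heck reaction (oxidative addition of the aryl bromide to zerovalent palladium, syn-carbopalladation at the CH2 carbon of the styrene, syn-β-hydride elimination), which should give the (E)-stilbene without touching the two stereocentres.

Step 10
Reactants: 14 2-nitrophloroglucinol (2-nitrobenzene-1,3,5-triol)
Product: 15 2-nitro-5-(TIPSO)benzene-1,3-diol
Conditions: TIPSCl (1.0 equiv), imidazole, DMF, 0 °C
Reagents that add atoms: triisopropylsilyl chloride, CC(C)[Si](Cl)(C(C)C)C(C)C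
Why: Site-selective O-silylation, since the hydroxyl para to the nitro group is the most acidic and the only one not hydrogen-bonded to it.

Step 11
Reactants: 15 2-nitro-5-(TIPSO)benzene-1,3-diol
Product: 16 3-hydroxy-2-nitro-5-(TIPSO)phenyl trifluoromethanesulfonate
Conditions: PhNTf2 (1.0 equiv), Et3N, CH2Cl2, 0 °C to rt
Reagents that add atoms: N-phenylbis(trifluoromethanesulfonimide), O=S(=O)(N(c1ccccc1)S(=O)(=O)C(F)(F)F)C(F)(F)F
Why: Monotriflation of one of two equivalent hydroxyls with a mild triflyl donor, after which the electron-poorer product phenol should react more slowly than the diol.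

Step 12
Reactants: 16 3-hydroxy-2-nitro-5-(TIPSO)phenyl trifluoromethanesulfonate
Product: 17 2-amino-3-hydroxy-5-(TIPSO)phenyl trifluoromethanesulfonate
Conditions: H2 (1 atm), 5% Pt/C (sulfided), EtOAc, rt; used at once
Reagents that add atoms: none
Why: Chemoselective catalytic hydrogenation of the nitro group, which should leave the aryl triflate and the silyl ether intact.

Step 13
Reactants: 17 2-amino-3-hydroxy-5-(TIPSO)phenyl trifluoromethanesulfonate
Product: 18 6-diazo-5-oxo-3-(TIPSO)cyclohexa-1,3-dien-1-yl trifluoromethanesulfonate (o-quinone diazide)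
Conditions: t-BuONO (1.2 equiv), CH2Cl2/MeCN, 0 °C, dark
Reagents that add atoms: tert-butyl nitrite, CC(C)(C)ON=O
Why: Diazotisation of the o-aminophenol with an alkyl nitrite to the neutral o-quinone diazide, as in step 5.

Step 14
Reactants: 18 6-diazo-5-oxo-3-(TIPSO)cyclohexa-1,3-dien-1-yl trifluoromethanesulfonate; 13 (2S,3S)-7-[(E)-2-[3,5-bis(TBSO)phenyl]ethenyl]-2-[2,4-bis(TBSO)phenyl]-3-[3,5-bis(TBSO)phenyl]-4-(TIPSO)-2,3-dihydrobenzofuran
Product: 20 (2S,3S)-3-[3,5-bis(TBSO)phenyl]-2-[(2S,3S)-2-[2,4-bis(TBSO)phenyl]-3-[3,5-bis(TBSO)phenyl]-4-(TIPSO)-2,3-dihydrobenzofuran-7-yl]-6-(TIPSO)-2,3-dihydrobenzofuran-4-yl trifluoromethanesulfonate (both rings 2,3-trans), via aryloxide/benzylic-cation zwitterion 19 (not isolated)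
Conditions: Rh2(PTTL)4 (2 mol %; the enantiomer that gives the new (2S,3S) ring), 18 (1.5 equiv, slow addition), PhCF3, 40 °C, dark
Reagents that add atoms: none
Why: Proposed new method: the same catalyst-controlled ketocarbene (3+2) annulation as in step 6 (closest known type: the Rh2(OAc)4-promoted cycloaddition of o-quinone diazides and 2-diazo-1,3-diones with styrenes and enol ethers), in which the alkene carbon carrying the 3,5-bis(silyloxy)phenyl group attacks the carbene carbon, the cation next to the 7-dihydrobenzofuranyl ring (ortho ring oxygen, para silyloxy group) is captured by the aryloxide of zwitterion 19, C3 is set by the catalyst and C2 trans to it by ring closure.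

Step 15
Reactants: 20 the bis(dihydrobenzofuran) triflate; 21 4-(TBSO)styrene
Product: 22 nona-O-silyl ether of the target [20 with the triflate replaced by (E)-2-[4-(TBSO)phenyl]ethenyl]
Conditions: PdCl2(PPh3)2 (10 mol %), LiCl, Et3N, DMF, 90 °C
Reagents that add atoms: none
Why: Mizoroki–Heck reaction of the aryl triflate with the styrene (chloride-assisted neutral pathway), which should give the (E)-stilbene at C4 of the second dihydrobenzofuran.

Step 16
Reactants: 22 nona-O-silyl ether of the target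
Product: 23 (2S,3S)-2-(2,4-dihydroxyphenyl)-3-(3,5-dihydroxyphenyl)-7-[(2S,3S)-3-(3,5-dihydroxyphenyl)-6-hydroxy-4-[(E)-2-(4-hydroxyphenyl)ethenyl]-2,3-dihydrobenzofuran-2-yl]-2,3-dihydrobenzofuran-4-ol (target)
Conditions: Bu4NF (12 equiv), AcOH (12 equiv), THF, 0 °C to rt, under argon
Reagents that add atoms: none
Why: Fluoride-mediated cleavage of all nine aryl silyl ethers, buffered with acetic acid so that the phenols are released without phenoxide-driven opening of the benzylic C2–O bonds; the stereocentres and the E-alkene are not touched.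

Compound list
1 | oxyresveratrol | Oc1ccc(/C=C/c2cc(O)cc(O)c2)c(O)c1 | starting material
2 | (E)-2,4,3′,5′-tetrakis(TBSO)stilbene | CC(C)(C)[Si](C)(C)Oc1ccc(/C=C/c2cc(O[Si](C)(C)C(C)(C)C)cc(O[Si](C)(C)C(C)(C)C)c2)c(O[Si](C)(C)C(C)(C)C)c1 | intermediate
3 | 2-nitroresorcinol | Oc1cccc(O)c1[N+](=O)[O-] | starting material
4 | 4-bromo-2-nitrobenzene-1,3-diol | Oc1ccc(Br)c(O)c1[N+](=O)[O-] | intermediate
5 | 6-bromo-2-nitro-3-(TIPSO)phenol | Oc1c(Br)ccc(O[Si](C(C)C)(C(C)C)C(C)C)c1[N+](=O)[O-] | intermediate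
6 | 2-amino-6-bromo-3-(TIPSO)phenol | Nc1c(O)c(Br)ccc1O[Si](C(C)C)(C(C)C)C(C)C | intermediate
7 | 6-bromo-2-diazo-3-(TIPSO)cyclohexa-3,5-dien-1-one | [N-]=[N+]=C1C(=O)C(Br)=CC=C1O[Si](C(C)C)(C(C)C)C(C)C | intermediate
8 | ring-opened zwitterion of 9 (aryloxide with benzylic cation; diarylmethine carbon configured as C3 of 9) | [O-]c1c(Br)ccc(O[Si](C(C)C)(C(C)C)C(C)C)c1[C@H](c1cc(O[Si](C)(C)C(C)(C)C)cc(O[Si](C)(C)C(C)(C)C)c1)[CH+]c1ccc(O[Si](C)(C)C(C)(C)C)cc1O[Si](C)(C)C(C)(C)C | intermediate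
9 | (2S,3S)-7-bromo-2-[2,4-bis(TBSO)phenyl]-3-[3,5-bis(TBSO)phenyl]-4-(TIPSO)-2,3-dihydrobenzofuran | Brc1ccc(O[Si](C(C)C)(C(C)C)C(C)C)c2c1O[C@H](c1ccc(O[Si](C)(C)C(C)(C)C)cc1O[Si](C)(C)C(C)(C)C)[C@H]2c1cc(O[Si](C)(C)C(C)(C)C)cc(O[Si](C)(C)C(C)(C)C)c1 | intermediate
10 | 3,5-dihydroxybenzaldehyde | O=Cc1cc(O)cc(O)c1 | starting material
11 | 3,5-bis(TBSO)benzaldehyde | O=Cc1cc(O[Si](C)(C)C(C)(C)C)cc(O[Si](C)(C)C(C)(C)C)c1 | intermediate
12 | 3,5-bis(TBSO)styrene | C=Cc1cc(O[Si](C)(C)C(C)(C)C)cc(O[Si](C)(C)C(C)(C)C)c1 | intermediate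
13 | (2S,3S)-7-[(E)-2-[3,5-bis(TBSO)phenyl]ethenyl]-2-[2,4-bis(TBSO)phenyl]-3-[3,5-bis(TBSO)phenyl]-4-(TIPSO)-2,3-dihydrobenzofuran | CC(C)(C)[Si](C)(C)Oc1cc(/C=C/c2ccc(O[Si](C(C)C)(C(C)C)C(C)C)c3c2O[C@H](c2ccc(O[Si](C)(C)C(C)(C)C)cc2O[Si](C)(C)C(C)(C)C)[C@H]3c2cc(O[Si](C)(C)C(C)(C)C)cc(O[Si](C)(C)C(C)(C)C)c2)cc(O[Si](C)(C)C(C)(C)C)c1 | intermediate
14 | 2-nitrophloroglucinol | Oc1cc(O)c([N+](=O)[O-])c(O)c1 | starting material
15 | 2-nitro-5-(TIPSO)benzene-1,3-diol | Oc1cc(O[Si](C(C)C)(C(C)C)C(C)C)cc(O)c1[N+](=O)[O-] | intermediate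
16 | 3-hydroxy-2-nitro-5-(TIPSO)phenyl trifluoromethanesulfonate | Oc1cc(O[Si](C(C)C)(C(C)C)C(C)C)cc(OS(=O)(=O)C(F)(F)F)c1[N+](=O)[O-] | intermediate
17 | 2-amino-3-hydroxy-5-(TIPSO)phenyl trifluoromethanesulfonate | Nc1c(O)cc(O[Si](C(C)C)(C(C)C)C(C)C)cc1OS(=O)(=O)C(F)(F)F | intermediate
18 | 6-diazo-5-oxo-3-(TIPSO)cyclohexa-1,3-dien-1-yl trifluoromethanesulfonate | [N-]=[N+]=C1C(=O)C=C(O[Si](C(C)C)(C(C)C)C(C)C)C=C1OS(=O)(=O)C(F)(F)F | intermediate
19 | ring-opened zwitterion of 20 (aryloxide with benzylic cation; diarylmethine carbon configured as C3 of the new ring of 20) | [O-]c1cc(O[Si](C(C)C)(C(C)C)C(C)C)cc(OS(=O)(=O)C(F)(F)F)c1[C@H](c1cc(O[Si](C)(C)C(C)(C)C)cc(O[Si](C)(C)C(C)(C)C)c1)[CH+]c1ccc(O[Si](C(C)C)(C(C)C)C(C)C)c2c1O[C@H](c1ccc(O[Si](C)(C)C(C)(C)C)cc1O[Si](C)(C)C(C)(C)C)[C@H]2c1cc(O[Si](C)(C)C(C)(C)C)cc(O[Si](C)(C)C(C)(C)C)c1 | intermediate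
20 | (2S,3S)-3-[3,5-bis(TBSO)phenyl]-2-[(2S,3S)-2-[2,4-bis(TBSO)phenyl]-3-[3,5-bis(TBSO)phenyl]-4-(TIPSO)-2,3-dihydrobenzofuran-7-yl]-6-(TIPSO)-2,3-dihydrobenzofuran-4-yl trifluoromethanesulfonate | FC(F)(F)S(=O)(=O)Oc1cc(O[Si](C(C)C)(C(C)C)C(C)C)cc2c1[C@H](c1cc(O[Si](C)(C)C(C)(C)C)cc(O[Si](C)(C)C(C)(C)C)c1)[C@@H](c1ccc(O[Si](C(C)C)(C(C)C)C(C)C)c3c1O[C@H](c1ccc(O[Si](C)(C)C(C)(C)C)cc1O[Si](C)(C)C(C)(C)C)[C@H]3c1cc(O[Si](C)(C)C(C)(C)C)cc(O[Si](C)(C)C(C)(C)C)c1)O2 | intermediate
21 | 4-(TBSO)styrene | C=Cc1ccc(O[Si](C)(C)C(C)(C)C)cc1 | starting material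
22 | nona-O-silyl ether of the target (seven TBS, two TIPS) | CC(C)(C)[Si](C)(C)Oc1ccc(/C=C/c2cc(O[Si](C(C)C)(C(C)C)C(C)C)cc3c2[C@H](c2cc(O[Si](C)(C)C(C)(C)C)cc(O[Si](C)(C)C(C)(C)C)c2)[C@@H](c2ccc(O[Si](C(C)C)(C(C)C)C(C)C)c4c2O[C@H](c2ccc(O[Si](C)(C)C(C)(C)C)cc2O[Si](C)(C)C(C)(C)C)[C@H]4c2cc(O[Si](C)(C)C(C)(C)C)cc(O[Si](C)(C)C(C)(C)C)c2)O3)cc1 | intermediate
23 | target, (2S,3S)/(2S,3S) bis(trans-dihydrobenzofuran) | Oc1ccc(/C=C/c2cc(O)cc3c2[C@H](c2cc(O)cc(O)c2)[C@@H](c2ccc(O)c4c2O[C@H](c2ccc(O)cc2O)[C@H]4c2cc(O)cc(O)c2)O3)cc1 | target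

Total step count: 16.
Longest linear sequence: 9 steps (steps 2, 3, 4, 5, 6, 9, 14, 15, 16, from 2-nitroresorcinol).

Steps most likely to fail

1. Step 6 (Proposed new method). The carbene may be diverted into arylation of the electron-rich 3,5-bis(silyloxy)phenyl ring of 2 or into dimerisation instead of adding to the hindered 1,2-disubstituted alkene, and facial discrimination by the catalyst may be insufficient. The fallback uses known chemistry with a different bond order; it sets out from 7 and 11 and comes back at 9. Iodo-dediazoniation of 7 (KI, aq. H2SO4, MeCN, 0 °C) should give 6-bromo-2-iodo-3-(TIPSO)phenol F1. Iodine–magnesium exchange (i-PrMgCl, 2.1 equiv, THF, −20 °C, the bromide being left) and addition to 11 give the o-hydroxybenzhydrol F2, which already holds the C3a–C3 bond. p-Toluenesulfinic acid (CH2Cl2, rt) converts it into the sulfone F3, a base-triggered o-quinone methide precursor. In parallel, 2,4-dihydroxybenzaldehyde is silylated to 2,4-bis(TBSO)benzaldehyde F4, reduced with NaBH4 to 2,4-bis(TBSO)benzyl alcohol F5 and converted with tetrahydrothiophene and HBF4·OEt2 into the S-benzyl tetrahydrothiophenium tetrafluoroborate F6. F3 and F6 with Cs2CO3 (CH2Cl2, rt) undergo the known o-quinone methide/sulfonium ylide [4+1] annulation, which forms C2–C3 and O1–C2 and should give racemic trans-9. Preparative HPLC on a chiral stationary phase then removes the (2R,3R)-enantiomer F7, and 9 re-enters at step 9.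

2. Step 14 (Proposed new method). The catalyst has to override the resident stereocentres of 13, so facial selectivity may be poor, and the carbene may attack one of the four electron-rich arene rings. The fallback gives up catalyst control and uses the known achiral form of the cycloaddition; it sets out from 13 and 18 and comes back at 20. With Rh2(OAc)4 (PhCF3, 60 °C) the annulation should give both trans adducts; because 13 is a single enantiomer these are diastereomers, not enantiomers, and are separated by chromatography on silica. 20 goes on to step 15 and the diastereomer with the (2R,3R)-configured new ring, F8, is discarded.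

3. Step 3. Silylation may occur at the wrong hydroxyl or twice (loss of site selectivity between two hydroxyls that both flank the nitro group). The fallback reverses the order of bromination and silylation; it sets out from 3 and comes back at 5. The symmetric diol 3 is monosilylated (TIPSCl, 1.0 equiv, imidazole, CH2Cl2), which poses no regiochemical question, to 2-nitro-3-(TIPSO)phenol F9. Amine-directed ortho-bromination of the free phenol (NBS, i-Pr2NH 10 mol %, CH2Cl2, 0 °C) then places bromine next to the hydroxyl, para to the silyl ether whose bulk shields the other open position, and gives 5.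

Further compounds
F1 | step 6 | 6-bromo-2-iodo-3-(TIPSO)phenol | Oc1c(Br)ccc(O[Si](C(C)C)(C(C)C)C(C)C)c1I
F2 | step 6 | 6-bromo-2-[[3,5-bis(TBSO)phenyl](hydroxy)methyl]-3-(TIPSO)phenol (racemic) | Oc1c(Br)ccc(O[Si](C(C)C)(C(C)C)C(C)C)c1C(O)c1cc(O[Si](C)(C)C(C)(C)C)cc(O[Si](C)(C)C(C)(C)C)c1
F3 | step 6 | 6-bromo-2-[[3,5-bis(TBSO)phenyl](4-methylbenzenesulfonyl)methyl]-3-(TIPSO)phenol (racemic) | Oc1c(Br)ccc(O[Si](C(C)C)(C(C)C)C(C)C)c1C(c1cc(O[Si](C)(C)C(C)(C)C)cc(O[Si](C)(C)C(C)(C)C)c1)S(=O)(=O)c1ccc(C)cc1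
F4 | step 6 | 2,4-bis(TBSO)benzaldehyde | O=Cc1ccc(O[Si](C)(C)C(C)(C)C)cc1O[Si](C)(C)C(C)(C)C
F5 | step 6 | 2,4-bis(TBSO)benzyl alcohol | OCc1ccc(O[Si](C)(C)C(C)(C)C)cc1O[Si](C)(C)C(C)(C)C
F6 | step 6 | 1-[2,4-bis(TBSO)benzyl]tetrahydrothiophenium tetrafluoroborate | CC(C)(C)[Si](C)(C)Oc1ccc(C[S+]2CCCC2)c(O[Si](C)(C)C(C)(C)C)c1.F[B-](F)(F)F
F7 | step 6 | (2R,3R)-enantiomer of 9 | Brc1ccc(O[Si](C(C)C)(C(C)C)C(C)C)c2c1O[C@@H](c1ccc(O[Si](C)(C)C(C)(C)C)cc1O[Si](C)(C)C(C)(C)C)[C@@H]2c1cc(O[Si](C)(C)C(C)(C)C)cc(O[Si](C)(C)C(C)(C)C)c1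
F8 | step 14 | diastereomer of 20 with the (2R,3R)-configured triflate-bearing ring | FC(F)(F)S(=O)(=O)Oc1cc(O[Si](C(C)C)(C(C)C)C(C)C)cc2c1[C@@H](c1cc(O[Si](C)(C)C(C)(C)C)cc(O[Si](C)(C)C(C)(C)C)c1)[C@H](c1ccc(O[Si](C(C)C)(C(C)C)C(C)C)c3c1O[C@H](c1ccc(O[Si](C)(C)C(C)(C)C)cc1O[Si](C)(C)C(C)(C)C)[C@H]3c1cc(O[Si](C)(C)C(C)(C)C)cc(O[Si](C)(C)C(C)(C)C)c1)O2
F9 | step 3 | 2-nitro-3-(TIPSO)phenol | Oc1cccc(O[Si](C(C)C)(C(C)C)C(C)C)c1[N+](=O)[O-]
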